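Assumption: the target has no stereocentre and no stereogenic double bond, so it is achiral; "single enantiomer" is met by the compound itself and nothing has to be set.

**Retrosynthetic overview**
- Last bond made: pyranone C3–CH2–aryl. The target splits into 6-ethyl-4-hydroxy-5-methyl-2-pyranone, a CH2 unit (iminium salt) and the acylphloroglucinol methyl ether that has one free ring CH.
- The prenyl group comes off by C-prenylation at the ring carbon between the two free hydroxyls of the mono-methyl ether.
- Key disconnection: the aryl O–CH3 bond. One ortho-selective O-methylation of symmetric 2,4,6-trihydroxyisobutyrophenone (new dianion method) decides which oxygen is capped, and so where the prenyl group and the bridge must go.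
- The trihydroxy ketone comes from phloroglucinol and isobutyryl chloride. The pyranone comes from the silyl enol ether of pentan-3-one and malonyl dichloride (C-acylation, then ring-closing C–O lactonisation).
- Rings: the benzene ring is bought; the 2-pyranone is the only ring built (step 5), before the fragments are joined.

**Route**

Step 1
Reactants: 1 benzene-1,3,5-triol (phloroglucinol); 2 2-methylpropanoyl chloride
Product: 3 2-methyl-1-(2,4,6-trihydroxyphenyl)propan-1-one
Conditions: AlCl3 (3.5 equiv), CH2Cl2/PhNO2, 0 → 40 °C; ice/aq. HCl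
Reagents that add atoms: none
Why: Friedel–Crafts acylation of the highly activated, symmetric triol; the Al-chelated, deactivated product resists a second acylation.

Step 2
Reactants: 3 2-methyl-1-(2,4,6-trihydroxyphenyl)propan-1-one
Product: 5 1-(2,4-dihydroxy-6-methoxyphenyl)-2-methylpropan-1-one, via dipotassium dianion 4 (not isolated)
Conditions: KOt-Bu (2.05 equiv), 18-crown-6 (2.1 equiv), DMF, −40 °C; MeOTs (1.0 equiv), −40 → 0 °C; aq. HCl quench
Reagents that add atoms: methyl 4-methylbenzenesulfonate, COS(=O)(=O)c1ccc(C)cc1
Why: Proposed new method: dianion-controlled ortho-O-methylation of a 2,4,6-trihydroxyaryl ketone – two equivalents of base remove the para-OH proton and then the proton of the ortho-OH that is not hydrogen-bonded to the carbonyl; the crown ether keeps K+ from chelating this ortho-phenoxide to the C=O, and this last-formed, more basic phenoxide (the para-phenoxide is the conjugate base of the stronger acid) attacks the hard electrophile MeOTs by SN2 to form the C–O bond; the product is only a stabilised para-phenoxide monoanion, far less nucleophilic than the dianion, so the reaction should stop at the mono-ether, and because the two ortho-OH groups of 3 are equivalent only one ortho-ether can form; dipolar aprotic solvent, free anion and a sulfonate leaving group disfavour ring C-methylation; closest known reaction type: Williamson O-alkylation of phenol dianions at the less acidic hydroxyl (as for 3,4-dihydroxybenzaldehyde) and the rule that the last-formed anion of a β-keto ester dianion reacts first.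

Step 3
Reactants: 5 1-(2,4-dihydroxy-6-methoxyphenyl)-2-methylpropan-1-one; 6 1-bromo-3-methylbut-2-ene (prenyl bromide)
Product: 7 1-[2,4-dihydroxy-6-methoxy-3-(3-methylbut-2-en-1-yl)phenyl]-2-methylpropan-1-one
Conditions: DBU (1.1 equiv), THF, 0 °C → rt; chromatography
Reagents that add atoms: none
Why: Base-mediated C-prenylation (C-alkylation of the ambident 4-phenoxide); the carbon between the phenoxide and the chelated 2-OH is the most nucleophilic and least hindered site, while the other free carbon is shielded by the in-plane O-methyl group.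

Step 4
Reactants: 8 pentan-3-one
Product: 9 (Z)-trimethyl(pent-2-en-3-yloxy)silane
Conditions: TMSOTf (1.1 equiv), Et3N (1.3 equiv), Et2O, 0 °C → rt; pentane extraction, distillation
Reagents that add atoms: trimethylsilyl trifluoromethanesulfonate, C[Si](C)(C)OS(=O)(=O)C(F)(F)F
Why: Soft enolisation and O-silylation (silyl enol ether formation) of a symmetric ketone; Z is the main isomer, and both isomers give the same pyranone.

Step 5
Reactants: 9 (Z)-trimethyl(pent-2-en-3-yloxy)silane; 10 propanedioyl dichloride (malonyl dichloride)
Product: 12 6-ethyl-4-hydroxy-5-methyl-2H-pyran-2-one, via 4-methyl-3,5-dioxoheptanoyl chloride 11 (not isolated)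
Conditions: Et2O, −78 °C → rt, 16 h
Reagents that add atoms: none
Why: Effenberger-type pyranone synthesis: C-acylation of the silyl enol ether by one acid chloride, then enol O-acylation by the second (ring-closing C–O lactonisation) gives the aromatic 4-hydroxy-2-pyranone as thermodynamic sink.

Step 6
Reactants: 12 6-ethyl-4-hydroxy-5-methyl-2H-pyran-2-one; 7 1-[2,4-dihydroxy-6-methoxy-3-(3-methylbut-2-en-1-yl)phenyl]-2-methylpropan-1-one
Product: 15 3-{[2,4-dihydroxy-6-methoxy-3-(3-methylbut-2-en-1-yl)-5-(2-methylpropanoyl)phenyl]methyl}-6-ethyl-4-hydroxy-5-methyl-2H-pyran-2-one, via pyranone Mannich base 13 (not isolated), via 3-methylidenepyran-2,4-dione 14 (not isolated)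
Conditions: 12, CH2=NMe2+ I− (1.05 equiv), MeCN, rt, 1 h; then 7 (1.0 equiv), 60 °C
Reagents that add atoms: N,N-dimethylmethyleneiminium iodide (Eschenmoser's salt), C=[N+](C)C.[I-]
Why: Mannich aminomethylation at pyranone C3, elimination of dimethylamine to the methylidene-pyrandione Michael acceptor, then Friedel–Crafts-type conjugate addition by the only unsubstituted ring carbon of 7, as in the known methylene-bridging of phloroglucinols to 4-hydroxypyranones.

**Compound list**
1 | benzene-1,3,5-triol (phloroglucinol) | Oc1cc(O)cc(O)c1 | starting material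
2 | 2-methylpropanoyl chloride | CC(C)C(=O)Cl | starting material
3 | 2-methyl-1-(2,4,6-trihydroxyphenyl)propan-1-one | CC(C)C(=O)c1c(O)cc(O)cc1O | intermediate
4 | dipotassium salt of 3 (para- and one ortho-phenoxide; other ortho-OH chelated) | CC(C)C(=O)c1c(O)cc([O-])cc1[O-].[K+].[K+] | intermediate (not isolated)
5 | 1-(2,4-dihydroxy-6-methoxyphenyl)-2-methylpropan-1-one | CC(C)C(=O)c1c(O)cc(O)cc1OC | intermediate
6 | 1-bromo-3-methylbut-2-ene | CC(C)=CCBr | starting material
7 | 1-[2,4-dihydroxy-6-methoxy-3-(3-methylbut-2-en-1-yl)phenyl]-2-methylpropan-1-one | CC(C)C(=O)c1c(O)c(CC=C(C)C)c(O)cc1OC | intermediate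
8 | pentan-3-one | CCC(=O)CC | starting material
9 | (Z)-trimethyl(pent-2-en-3-yloxy)silane | C/C=C(/CC)O[Si](C)(C)C | intermediate
10 | propanedioyl dichloride | O=C(Cl)CC(=O)Cl | starting material
11 | 4-methyl-3,5-dioxoheptanoyl chloride (racemic, enolising) | CCC(=O)C(C)C(=O)CC(=O)Cl | intermediate (not isolated)
12 | 6-ethyl-4-hydroxy-5-methyl-2H-pyran-2-one | CCc1oc(=O)cc(O)c1C | intermediate
13 | 3-[(dimethylamino)methyl]-6-ethyl-4-hydroxy-5-methyl-2H-pyran-2-one | CCc1oc(=O)c(CN(C)C)c(O)c1C | intermediate (not isolated)
14 | 6-ethyl-5-methyl-3-methylidene-2H-pyran-2,4(3H)-dione | CCC1=C(C)C(=O)C(=C)C(=O)O1 | intermediate (not isolated)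
15 | 3-{[2,4-dihydroxy-6-methoxy-3-(3-methylbut-2-en-1-yl)-5-(2-methylpropanoyl)phenyl]methyl}-6-ethyl-4-hydroxy-5-methyl-2H-pyran-2-one | CCc1oc(=O)c(Cc2c(O)c(CC=C(C)C)c(O)c(C(=O)C(C)C)c2OC)c(O)c1C | target

**Step count**
Total steps: 6. Longest linear sequence: 4 (steps 1, 2, 3, 6); the pyranone branch is steps 4 and 5.

**Three steps most likely to fail**

Step 2 (the proposed new step). The risks are para-O-methylation, double methylation and ring C-methylation. The isomers are told apart by NMR: 5 has two meta-coupled aromatic doublets and a chelated OH, while the para-ether shows a 2H singlet. Fallback (known chemistry, protecting-group differentiation instead of dianion control), from 3 back to 5: 3 is treated with MOMCl (2.2 equiv) and i-Pr2NEt in CH2Cl2. This caps the para-OH and one ortho-OH and leaves the chelated one, giving 1-[2-hydroxy-4,6-bis(methoxymethoxy)phenyl]-2-methylpropan-1-one F1. The remaining hydroxyl is methylated under forcing Williamson conditions (Me2SO4, K2CO3, acetone, reflux) to 1-[2-methoxy-4,6-bis(methoxymethoxy)phenyl]-2-methylpropan-1-one F2. HCl in MeOH at rt removes both MOM groups and gives 5.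

Step 3. The risks are the 5-prenyl regioisomer, O-prenyl ether and bis-prenylation, so the yield is likely moderate. Fallback (regiochemistry fixed by sigmatropic shifts instead of intermolecular C-alkylation), from 3 to 7: 3 is converted as above into the bis-MOM ether 1-[2-hydroxy-4,6-bis(methoxymethoxy)phenyl]-2-methylpropan-1-one F1. Its free hydroxyl is O-prenylated with 6 (K2CO3, DMF, 60 °C) to 1-[2,4-bis(methoxymethoxy)-6-[(3-methylbut-2-en-1-yl)oxy]phenyl]-2-methylpropan-1-one F3. Heating in N,N-diethylaniline at 200 °C brings about a para-Claisen–Cope sequence that places the prenyl group between the two MOM ethers, giving 1-[6-hydroxy-2,4-bis(methoxymethoxy)-3-(3-methylbut-2-en-1-yl)phenyl]-2-methylpropan-1-one F4. The liberated hydroxyl is methylated (Me2SO4, K2CO3, acetone) to 1-[6-methoxy-2,4-bis(methoxymethoxy)-3-(3-methylbut-2-en-1-yl)phenyl]-2-methylpropan-1-one F5. HCl in MeOH at rt then gives 7.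

Step 6. The risks are self-capture of 14 by unreacted 12 (methylene-bis-pyranone), O-alkylation, and slow attack at the carbon next to the methoxy group. Fallback (the electrophile is generated on the aryl partner instead of the pyranone), from 7 to 15: 7 is aminomethylated at its free ring carbon (aq. CH2O, Me2NH, EtOH, rt) to 1-[3-[(dimethylamino)methyl]-4,6-dihydroxy-2-methoxy-5-(3-methylbut-2-en-1-yl)phenyl]-2-methylpropan-1-one F6. Heating F6 with 12 in dioxane at 100 °C expels dimethylamine to give an ortho-quinone methide, which C3 of the pyranone traps by Michael addition to give 15. No bis-pyranone can form this way.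

**Further compounds**
F1 | step 2 | 1-[2-hydroxy-4,6-bis(methoxymethoxy)phenyl]-2-methylpropan-1-one | CC(C)C(=O)c1c(O)cc(OCOC)cc1OCOC
F2 | step 2 | 1-[2-methoxy-4,6-bis(methoxymethoxy)phenyl]-2-methylpropan-1-one | CC(C)C(=O)c1c(OC)cc(OCOC)cc1OCOC
F3 | step 3 | 1-[2,4-bis(methoxymethoxy)-6-[(3-methylbut-2-en-1-yl)oxy]phenyl]-2-methylpropan-1-one | CC(C)C(=O)c1c(OCC=C(C)C)cc(OCOC)cc1OCOC
F4 | step 3 | 1-[6-hydroxy-2,4-bis(methoxymethoxy)-3-(3-methylbut-2-en-1-yl)phenyl]-2-methylpropan-1-one | CC(C)C(=O)c1c(O)cc(OCOC)c(CC=C(C)C)c1OCOC
F5 | step 3 | 1-[6-methoxy-2,4-bis(methoxymethoxy)-3-(3-methylbut-2-en-1-yl)phenyl]-2-methylpropan-1-one | CC(C)C(=O)c1c(OC)cc(OCOC)c(CC=C(C)C)c1OCOC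
F6 | step 6 | 1-[3-[(dimethylamino)methyl]-4,6-dihydroxy-2-methoxy-5-(3-methylbut-2-en-1-yl)phenyl]-2-methylpropan-1-one | CC(C)C(=O)c1c(O)c(CC=C(C)C)c(O)c(CN(C)C)c1OC
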